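The ratio of two times tells whether solid is still feeding this flask when one acts: the wait up to the moment of acting over the feed time.

the same everywhere: solid first end groups 0.050 M
- epsilon: second end groups 0.0525 M; temperature 60 °C; the very flask that is asked about, followed so far
- eta: second end groups 0.079 M; temperature 55 °C; run made earlier
- flask: second end groups 0.0525 M; temperature 60 °C; time 8.0 d

| run | time / d | links / % | solid first end groups / % |
|---|---|---|---|
| epsilon | 0.333 | 2.5 | 81.9 |
| epsilon | 0.833 | 11.0 | 60.3 |
| epsilon | 1.67 | 23.5 | 31.7 |
| epsilon | 2.50 | 31.5 | 7.9 |
| epsilon | 4.00 | 33.9 | 0 |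
| epsilon | 5.00 | 32.7 | 0 |
| eta | 0.250 | 1.4 | 86.3 |
| eta | 0.417 | 4.3 | 78.3 |
| eta | 0.625 | 7.9 | 68.5 |
| eta | 1.25 | 21.0 | 45.6 |
| eta | 2.08 | 35.2 | 18.2 |
| eta | 3.00 | 43.6 | 0.1 |

(standard deviation of a reading: 0.3 percentage points)

- ochre: at 8.0 d take out 90% of the by-product then present, then wait 15 d
- blue: at 8.0 d add second end groups, 50.0% of the amount charged, then wait 15 d
- grey: at 8.0 d raise the temperature by 20 K, then wait 15 d
- amber: change nothing and wait 15 d more

- additions leave the volume as it is
- the analysis behind the earlier runs scatters by 0.3 percentage points, standard deviation
- at the start none of the solid first end groups is in solution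

- links, in percent of the solid first end groups first charged, at 8.0 d
- which option adds most links ("none" when 2 percentage points or less is all one gets) (ochre / blue / grey / amber / none)
- links present, in percent of the solid first end groups first charged, after blue
- links present, in percent of the solid first end groups first charged, after grey

The epsilon run is this flask followed so far. Between its last two readings with solid present, c of solid first end groups falls by 0.287 d⁻¹ as a share of the charge. Frozen at that rate, the 7.9% left at 2.50 d lasts until the feed time, the time at which the last solid enters solution: 2.78 d. The eta run, with the same charge of solid, reads similarly: 0.1% at 3.00 d.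

The epsilon links read 31.5% at 2.50 d, shortly before that time. They read 33.9% at 4.00 d and 32.7% at 5.00 d, a drop of 1.2 percentage points against a scatter of 0.3 points. The wait 8.0 d is longer than the feed time, by a factor of 2.88. So this flask should hold no solid by then. These readings do not tell where links will stand at that time, so the last reading, 32.7%, serves as a rough guide, and the options stay unranked.

The forecast gave 30% links, ochre as best, 28% after blue and 9% after grey, on the ground that “something is slowly draining the system”.

The flask gives 31.6% links, and grey is best with a gain of 16 points, against 5.4 points for ochre, 4.8 points for blue and −0.15 points for amber. Links stand at 36.3% after blue and 47.9% after grey.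

    solid first end groups ⇌ first end groups, rate k1*(cs1 - [first end groups]) while solid is left; crystals form when [first end groups] > cs1 (solubility = 36.0 mM, k = 5.90 × 10⁻⁴ min⁻¹)
    links ⇌ isomer of the product (K = 1.30, k = 4.50 × 10⁻⁴ min⁻¹, Ea = 120 kJ mol⁻¹, ΔH = −78.0 kJ mol⁻¹)
    first end groups + second end groups ⇌ links + by-product (K = 2.50, k = 0.0140 L mol⁻¹ min⁻¹, Ea = 76.0 kJ mol⁻¹, ΔH = −20.0 kJ mol⁻¹)
    (constants at 60 °C)

At 8.00 d this flask's step to links relaxes with a half-life of 0.669 d, and the step from links to isomer of the product with 0.605 d, both shorter than the wait 8.0 d. At 2.88 feed times, this flask holds 0% solid, and 15 d more moves links by −0.15 points. The neighbour flask charged with 0.013 M of solid has its feed time scaled to 0.722 d, and at 8.00 d it holds 0% solid and 41.4% links.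

The earlier runs and the new flask were computed for an exercise, and the scatter is random.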